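**Strategy.** The butyrolactone ring (O1, C2=O, C3, C4, C5) carries an arylmethyl group on each of the adjacent stereocentres C3 and C4. Both benzylic C–C bonds are traced back to one Diels–Alder reaction in which C3=C4 is the exocyclic alkene of an L-malic-acid-derived (Z)-alkylidene dioxolanone and the two benzylic carbons are the termini of a symmetrical (E,E)-1,4-diarylbutadiene. The cycloaddition sets C3 (face anti to the acetal tert-butyl group) and C4 (alkene geometry) at once; the two surplus ring carbons are then excised as CO. The dienophile carries a tert-butyl ester so that the future C5 can be unmasked as a free acid and reduced selectively.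

Key step: step 7

Remark on the chemistry: compounds 13–15 are drawn for the endo/exo mode expected to dominate (ester endo, ring carbonyl exo); the other mode differs only at the two aryl-bearing carbons and converges on the same 16. Alcohol 9 is taken as a commercial material (otherwise NaBH4 reduction of 7).

Step 1
Reactants: 1 L-malic acid; 2 pivalaldehyde
Product: 3 2-[(2S,4S)-2-tert-butyl-5-oxo-1,3-dioxolan-4-yl]acetic acid
Conditions: 2 (1.3 equiv), p-TsOH·H2O (cat.), H2SO4 (cat.), pentane, reflux, Dean–Stark; recrystallisation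
Reagents that add atoms: none
Why: Acid-catalysed acetalisation engages the α-hydroxy acid unit as the five-membered acylal without touching the malic stereocentre, and thermodynamic control places the tert-butyl group cis to the CH2CO2H arm, so the new acetal carbon should be S and the cis isomer should be obtained pure by crystallisation.

Step 2
Reactants: 3 2-[(2S,4S)-2-tert-butyl-5-oxo-1,3-dioxolan-4-yl]acetic acid
Product: 4 tert-butyl 2-[(2S,4S)-2-tert-butyl-5-oxo-1,3-dioxolan-4-yl]acetate
Conditions: Cl3CC(=NH)O-t-Bu (2 equiv), BF3·OEt2 (cat.), CH2Cl2/cyclohexane, rt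
Reagents that add atoms: tert-butyl 2,2,2-trichloroacetimidate, CC(C)(C)OC(=N)C(Cl)(Cl)Cl
Why: Acid-promoted O-alkylation of the carboxylic acid by the trichloroacetimidate (tert-butyl cation transfer) should give the ester under non-basic conditions that neither epimerise the ring stereocentre nor open the acid-stable dioxolanone.

Step 3
Reactants: 4 tert-butyl 2-[(2S,4S)-2-tert-butyl-5-oxo-1,3-dioxolan-4-yl]acetate
Product: 6 (2S,5Z)-2-tert-butyl-5-(2-tert-butoxy-2-oxoethylidene)-1,3-dioxolan-4-one, via bromodioxolanone 5 (not isolated)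
Conditions: NBS (1.1 equiv), AIBN (cat.), CCl4 (or PhCF3), reflux; then Et3N (1.5 equiv), CH2Cl2, 0 °C → rt
Reagents that add atoms: none
Why: Wohl–Ziegler radical bromination should take the captodatively stabilised ring C–H between oxygen and the carbonyl group, and amine-induced dehydrobromination of the resulting α-bromo ether should then give the conjugated exocyclic alkene, expected mainly as the Z isomer with the ester anti to the ring carbonyl (fumarate-like), a minor E isomer being removed by chromatography while the acetal stereocentre is not involved.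

Step 4
Reactants: 7 4-benzyloxy-3-methoxybenzaldehyde
Product: 8 (2E)-3-(4-benzyloxy-3-methoxyphenyl)prop-2-enal
Conditions: Ph3P=CHCHO (1.2 equiv), toluene, 90 °C
Reagents that add atoms: (triphenylphosphoranylidene)acetaldehyde, O=CC=P(c1ccccc1)(c1ccccc1)c1ccccc1
Why: Wittig olefination with the stabilised formylmethylene ylide is E-selective and should stop largely at the cinnamaldehyde stage because the conjugated, electron-rich product aldehyde is the poorer electrophile.

Step 5
Reactants: 9 (4-benzyloxy-3-methoxyphenyl)methanol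
Product: 11 diethyl [(4-benzyloxy-3-methoxyphenyl)methyl]phosphonate, via benzylic bromide 10 (not isolated)
Conditions: PBr3 (0.4 equiv), CH2Cl2, 0 °C; evaporate; then P(OEt)3 (3 equiv, neat), 120 °C
Reagents that add atoms: triethyl phosphite, CCOP(OCC)OCC
Why: Conversion of the electron-rich benzylic alcohol into its bromide followed by the Michaelis–Arbuzov reaction with triethyl phosphite is a standard, telescoped route to benzylic phosphonates, and the aryl benzyl ether is inert to both stages.

Step 6
Reactants: 11 diethyl [(4-benzyloxy-3-methoxyphenyl)methyl]phosphonate; 8 (2E)-3-(4-benzyloxy-3-methoxyphenyl)prop-2-enal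
Product: 12 (1E,3E)-1,4-bis(4-benzyloxy-3-methoxyphenyl)buta-1,3-diene
Conditions: NaH (1.2 equiv), THF, 0 °C → rt
Reagents that add atoms: none
Why: Horner–Wadsworth–Emmons olefination of the enal with the benzylic phosphonate anion should form the new double bond with E geometry, so the crystalline (E,E)-diene is expected.

Step 7
Reactants: 12 (1E,3E)-1,4-bis(4-benzyloxy-3-methoxyphenyl)buta-1,3-diene; 6 (2S,5Z)-2-tert-butyl-5-(2-tert-butoxy-2-oxoethylidene)-1,3-dioxolan-4-one
Product: 13 tert-butyl (2S,5S,6R,7R,10R)-7,10-bis(4-benzyloxy-3-methoxyphenyl)-2-tert-butyl-4-oxo-1,3-dioxaspiro[4.5]dec-8-ene-6-carboxylate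
Conditions: 6 (1.5 equiv), BHT (cat.), toluene (2 M), 130 °C, sealed tube
Reagents that add atoms: none
Why: The reaction is a concerted, suprafacial normal-electron-demand [4+2] cycloaddition between the s-cis diene, whose HOMO is raised by two para-alkoxyaryl groups, and the doubly acceptor-substituted exocyclic alkene of 6; the closest known reaction type is the Diels–Alder reaction of chiral 2-tert-butyl-5-alkylidene-1,3-dioxolan-4-ones with 1,3-dienes. The one new ring, the cyclohexene, is closed by intermolecular [4+2] cycloaddition in which both σ bonds (to the future C3 and C4) form in the same step, turning the ring carbon of 6 into a spiro centre. The spiro carbon (future C3) is set by approach of the diene to the π face anti to the tert-butyl group on the acetal carbon, and the ester-bearing carbon (future C4) is set relative to it by stereospecific retention of the Z geometry (ring oxygen and ester cis). The two aryl-bearing carbons are cis to each other because of the E,E geometry, and their relation to the rest follows the endo/exo mode (ester endo expected), which is irrelevant because both later become CH2. The step needs only π-facial selectivity and stereospecificity, secured by the acetal tert-butyl group and by running the reaction thermally without a Lewis acid so that no zwitterionic stepwise path can scramble the alkene geometry; no regiochemical question arises because the diene is symmetrical. Any adduct from the syn face would become a diastereomer of 16 after step 9 and should be removed there, which protects the enantiomeric purity of 20.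

Step 8
Reactants: 13 tert-butyl (2S,5S,6R,7R,10R)-7,10-bis(4-benzyloxy-3-methoxyphenyl)-2-tert-butyl-4-oxo-1,3-dioxaspiro[4.5]dec-8-ene-6-carboxylate
Product: 15 tert-butyl (2R,3R)-3-(4-benzyloxy-3-methoxyphenyl)-2-[(2S,4S)-4-[(1R)-1-(4-benzyloxy-3-methoxyphenyl)-2-oxoethyl]-2-tert-butyl-5-oxo-1,3-dioxolan-4-yl]-4-oxobutanoate, via cis-diol 14 (not isolated)
Conditions: OsO4 (5 mol %), NaIO4 (4 equiv), THF/pH 7 phosphate buffer, rt; crude used directly
Reagents that add atoms: sodium periodate, [Na+].[O-]I(=O)(=O)=O (terminal oxidant; the two aldehyde oxygens are relayed through osmium tetroxide, O=[Os](=O)(=O)=O)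
Why: In this Lemieux–Johnson oxidation OsO4 should syn-dihydroxylate the only alkene (expected from the face away from the aryl groups) and periodate should cleave the cis-glycol to the dialdehyde, while aryl benzyl ethers, the ester and the acylal are inert to both oxidants and the buffered, amine-free medium avoids enolisation-driven loss of the acetal oxygen next to the new aldehyde.

Step 9
Reactants: 15 tert-butyl (2R,3R)-3-(4-benzyloxy-3-methoxyphenyl)-2-[(2S,4S)-4-[(1R)-1-(4-benzyloxy-3-methoxyphenyl)-2-oxoethyl]-2-tert-butyl-5-oxo-1,3-dioxolan-4-yl]-4-oxobutanoate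
Product: 16 tert-butyl (2R)-3-(4-benzyloxy-3-methoxyphenyl)-2-[(2S,4S)-4-(4-benzyloxy-3-methoxybenzyl)-2-tert-butyl-5-oxo-1,3-dioxolan-4-yl]propanoate
Conditions: RhCl(PPh3)3 (2.3 equiv), degassed toluene, 110 °C
Reagents that add atoms: none
Why: In the Tsuji–Wilkinson decarbonylation each aldehyde C–H adds oxidatively to monovalent rhodium, CO is extruded from the acyl complex and C–H reductive elimination leaves a CH2Ar group, so both aryl-bearing stereocentres vanish (endo/exo isomers converge) while the neutral conditions leave C3, C4 and the acetal untouched.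

Step 10
Reactants: 16 tert-butyl (2R)-3-(4-benzyloxy-3-methoxyphenyl)-2-[(2S,4S)-4-(4-benzyloxy-3-methoxybenzyl)-2-tert-butyl-5-oxo-1,3-dioxolan-4-yl]propanoate
Product: 17 (2R)-3-(4-benzyloxy-3-methoxyphenyl)-2-[(2S,4S)-4-(4-benzyloxy-3-methoxybenzyl)-2-tert-butyl-5-oxo-1,3-dioxolan-4-yl]propanoic acid
Conditions: TFA/CH2Cl2 (1:4), 0 °C → rt
Reagents that add atoms: none
Why: Acidolysis of the tert-butyl ester (alkyl–oxygen cleavage through the tert-butyl cation, lost as isobutene) should free the C5 carboxyl group, whereas the dioxolanone, itself formed under stronger acid, and the aryl benzyl ethers survive and no base is present that could epimerise C4.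

Step 11
Reactants: 17 (2R)-3-(4-benzyloxy-3-methoxyphenyl)-2-[(2S,4S)-4-(4-benzyloxy-3-methoxybenzyl)-2-tert-butyl-5-oxo-1,3-dioxolan-4-yl]propanoic acid
Product: 19 (3S,4S)-3,4-bis(4-benzyloxy-3-methoxybenzyl)-3-hydroxyoxolan-2-one, via primary alcohol 18 (not isolated)
Conditions: BH3·SMe2 (3 equiv), THF, 0 °C → rt; MeOH; then p-TsOH·H2O (cat.), toluene, 40 °C
Reagents that add atoms: none
Why: Chemoselective borane reduction takes the free carboxylic acid through its acyloxyborane much faster than the ester-type carbonyl of the dioxolanone, and the resulting primary alcohol should then undergo acid-catalysed 5-exo-trig transacylation onto that carbonyl, expelling pivalaldehyde and unveiling the C3 hydroxyl, so the lactone regiochemistry is unambiguous and neither stereocentre is touched.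

Step 12
Reactants: 19 (3S,4S)-3,4-bis(4-benzyloxy-3-methoxybenzyl)-3-hydroxyoxolan-2-one
Product: 20 (3S,4S)-3-hydroxy-3,4-bis(4-hydroxy-3-methoxybenzyl)oxolan-2-one
Conditions: H2 (1 atm), Pd/C (10 wt %), EtOAc/MeOH, rt
Reagents that add atoms: none
Why: Catalytic hydrogenolysis should cleave the two aryl benzyl ethers to the phenols, the lactone, the tertiary non-benzylic alcohol and both stereocentres being inert to H2 over Pd/C.

**Compound list**

1 | L-malic acid, (2S)-2-hydroxybutanedioic acid | OC(=O)C[C@H](O)C(=O)O | starting material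
2 | pivalaldehyde | CC(C)(C)C=O | starting material
3 | 2-[(2S,4S)-2-tert-butyl-5-oxo-1,3-dioxolan-4-yl]acetic acid (cis) | CC(C)(C)[C@H]1O[C@@H](CC(=O)O)C(=O)O1 | intermediate
4 | tert-butyl 2-[(2S,4S)-2-tert-butyl-5-oxo-1,3-dioxolan-4-yl]acetate | CC(C)(C)[C@H]1O[C@@H](CC(=O)OC(C)(C)C)C(=O)O1 | intermediate
5 | 4-bromo derivative of 4, bromine expected trans to the tert-butyl group (formally 2R,4R) | CC(C)(C)[C@H]1O[C@@](Br)(CC(=O)OC(C)(C)C)C(=O)O1 | intermediate
6 | (2S,5Z)-2-tert-butyl-5-(2-tert-butoxy-2-oxoethylidene)-1,3-dioxolan-4-one | CC(C)(C)[C@@H]1OC(=O)/C(=C/C(=O)OC(C)(C)C)O1 | intermediate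
7 | 4-benzyloxy-3-methoxybenzaldehyde | COc1cc(C=O)ccc1OCc1ccccc1 | starting material
8 | (2E)-3-(4-benzyloxy-3-methoxyphenyl)prop-2-enal | COc1cc(/C=C/C=O)ccc1OCc1ccccc1 | intermediate
9 | (4-benzyloxy-3-methoxyphenyl)methanol | COc1cc(CO)ccc1OCc1ccccc1 | starting material
10 | 4-benzyloxy-3-methoxybenzyl bromide | COc1cc(CBr)ccc1OCc1ccccc1 | intermediate
11 | diethyl [(4-benzyloxy-3-methoxyphenyl)methyl]phosphonate | CCOP(=O)(Cc1ccc(OCc2ccccc2)c(OC)c1)OCC | intermediate
12 | (1E,3E)-1,4-bis(4-benzyloxy-3-methoxyphenyl)buta-1,3-diene | COc1cc(/C=C/C=C/c2ccc(OCc3ccccc3)c(OC)c2)ccc1OCc1ccccc1 | intermediate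
13 | tert-butyl (2S,5S,6R,7R,10R)-7,10-bis(4-benzyloxy-3-methoxyphenyl)-2-tert-butyl-4-oxo-1,3-dioxaspiro[4.5]dec-8-ene-6-carboxylate (new spiro bond anti to tert-butyl; ring oxygen, ester and both aryl groups on one face) | CC(C)(C)OC(=O)[C@@H]1[C@H](c3ccc(OCc4ccccc4)c(OC)c3)C=C[C@H](c3ccc(OCc4ccccc4)c(OC)c3)[C@]12O[C@H](C(C)(C)C)OC2=O | intermediate
14 | 8,9-cis-diol of 13, hydroxyl groups on the ring face opposite the aryl groups | CC(C)(C)OC(=O)[C@@H]1[C@H](c3ccc(OCc4ccccc4)c(OC)c3)[C@@H](O)[C@@H](O)[C@H](c3ccc(OCc4ccccc4)c(OC)c3)[C@]12O[C@H](C(C)(C)C)OC2=O | intermediate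
15 | tert-butyl (2R,3R)-3-(4-benzyloxy-3-methoxyphenyl)-2-[(2S,4S)-4-[(1R)-1-(4-benzyloxy-3-methoxyphenyl)-2-oxoethyl]-2-tert-butyl-5-oxo-1,3-dioxolan-4-yl]-4-oxobutanoate | CC(C)(C)OC(=O)[C@H]([C@H](c1ccc(OCc2ccccc2)c(OC)c1)C=O)[C@@]1(O[C@H](C(C)(C)C)OC1=O)[C@@H](c1ccc(OCc2ccccc2)c(OC)c1)C=O | intermediate
16 | tert-butyl (2R)-3-(4-benzyloxy-3-methoxyphenyl)-2-[(2S,4S)-4-(4-benzyloxy-3-methoxybenzyl)-2-tert-butyl-5-oxo-1,3-dioxolan-4-yl]propanoate | CC(C)(C)OC(=O)[C@H](Cc1ccc(OCc2ccccc2)c(OC)c1)[C@@]1(O[C@H](C(C)(C)C)OC1=O)Cc1ccc(OCc2ccccc2)c(OC)c1 | intermediate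
17 | (2R)-3-(4-benzyloxy-3-methoxyphenyl)-2-[(2S,4S)-4-(4-benzyloxy-3-methoxybenzyl)-2-tert-butyl-5-oxo-1,3-dioxolan-4-yl]propanoic acid | OC(=O)[C@H](Cc1ccc(OCc2ccccc2)c(OC)c1)[C@@]1(O[C@H](C(C)(C)C)OC1=O)Cc1ccc(OCc2ccccc2)c(OC)c1 | intermediate
18 | (2S,5S)-5-(4-benzyloxy-3-methoxybenzyl)-5-[(2S)-1-(4-benzyloxy-3-methoxyphenyl)-3-hydroxypropan-2-yl]-2-tert-butyl-1,3-dioxolan-4-one | OC[C@H](Cc1ccc(OCc2ccccc2)c(OC)c1)[C@@]1(O[C@H](C(C)(C)C)OC1=O)Cc1ccc(OCc2ccccc2)c(OC)c1 | intermediate
19 | (3S,4S)-3,4-bis(4-benzyloxy-3-methoxybenzyl)-3-hydroxyoxolan-2-one | COc1cc(C[C@H]2COC(=O)[C@]2(O)Cc2ccc(OCc3ccccc3)c(OC)c2)ccc1OCc1ccccc1 | intermediate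
20 | (3S,4S)-3-hydroxy-3,4-bis(4-hydroxy-3-methoxybenzyl)oxolan-2-one | COc1cc(C[C@H]2COC(=O)[C@]2(O)Cc2ccc(O)c(OC)c2)ccc1O | target

**Step count and risk**

Total steps: 12. Longest linear sequence: 9 steps (steps 1–3 and 7–12, from L-malic acid).

Steps most likely to fail:

Step 7. The cycloaddition may not proceed at a useful rate, because both diene termini carry aryl groups and the alkene is trisubstituted; prolonged heating may instead polymerise either partner or erode the facial selectivity. The fallback builds the two benzylic bonds by enolate alkylation; it sets out from 1 and returns to the route at 17, making steps 3–10 unnecessary. Fischer esterification of 1 (i-PrOH, cat. H2SO4, reflux) should give diisopropyl (2S)-2-hydroxybutanedioate F1. Its alkoxide enolate (LiHMDS, 2.2 equiv, THF, −78 °C) should be benzylated by bromide 10 (isolated after the PBr3 stage of step 5) anti to the oxygen substituent (Fráter–Seebach alkylation) to give diisopropyl (2S,3R)-3-(4-benzyloxy-3-methoxybenzyl)-2-hydroxybutanedioate F2. Saponification (KOH, aqueous MeOH, then acid) should give (2S,3R)-3-(4-benzyloxy-3-methoxybenzyl)-2-hydroxybutanedioic acid F3. Acetalisation with 2 under the conditions of step 1 should give the cis-dioxolanone (2R)-3-(4-benzyloxy-3-methoxyphenyl)-2-[(2S,4S)-2-tert-butyl-5-oxo-1,3-dioxolan-4-yl]propanoic acid F4. Its dianion (LiHMDS, 3 equiv, THF, −78 °C) should be benzylated by 10 on the ring face anti to the tert-butyl group, which gives 17.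

Step 9. The benzylic alkylrhodium hydride may undergo β-hydride elimination to a styrene instead of reductive elimination, the acetal oxygen β to one aldehyde may be eliminated, or the second, more hindered aldehyde may fail to decarbonylate. The fallback removes the carbons as CO2 by radical chemistry; it sets out from 15 and returns at 16. Pinnick oxidation (NaClO2, NaH2PO4, 2-methyl-2-butene, t-BuOH/H2O) should give the dicarboxylic acid F5. Twofold hydrodecarboxylation under photoredox catalysis (9-mesityl-10-phenylacridinium tetrafluoroborate cat., (PhS)2 cat., i-Pr2NEt in sub-stoichiometric amount, 2,2,2-trifluoroethanol, blue LEDs), in which each benzylic radical is capped by hydrogen-atom transfer from thiophenol, should give 16 with the tert-butyl ester untouched.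

Step 8. Osmylation of the ring alkene may be very slow, since it is flanked by two aryl-bearing carbons and a quaternary centre, and long exposure may over-oxidise or enolise the dialdehyde. The fallback replaces osmylation by electrophilic epoxidation; it sets out from 13 and returns at 15. Epoxidation (m-CPBA, NaHCO3, CH2Cl2) should give the 8,9-epoxide F6, expected on the face away from the aryl groups. Periodic acid (H5IO6, THF/H2O) should open it to a glycol and cleave that in the same flask to 15.

Further compounds
F1 | step 7 | diisopropyl (2S)-2-hydroxybutanedioate | CC(C)OC(=O)C[C@H](O)C(=O)OC(C)C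
F2 | step 7 | diisopropyl (2S,3R)-3-(4-benzyloxy-3-methoxybenzyl)-2-hydroxybutanedioate | CC(C)OC(=O)[C@@H](O)[C@@H](Cc1ccc(OCc2ccccc2)c(OC)c1)C(=O)OC(C)C
F3 | step 7 | (2S,3R)-3-(4-benzyloxy-3-methoxybenzyl)-2-hydroxybutanedioic acid | OC(=O)[C@@H](O)[C@@H](Cc1ccc(OCc2ccccc2)c(OC)c1)C(=O)O
F4 | step 7 | (2R)-3-(4-benzyloxy-3-methoxyphenyl)-2-[(2S,4S)-2-tert-butyl-5-oxo-1,3-dioxolan-4-yl]propanoic acid | OC(=O)[C@H](Cc1ccc(OCc2ccccc2)c(OC)c1)[C@@H]1O[C@H](C(C)(C)C)OC1=O
F5 | step 9 | dicarboxylic acid from 15 (each CHO oxidised to CO2H, other centres as in 15) | CC(C)(C)OC(=O)[C@H]([C@H](c1ccc(OCc2ccccc2)c(OC)c1)C(=O)O)[C@@]1(O[C@H](C(C)(C)C)OC1=O)[C@@H](c1ccc(OCc2ccccc2)c(OC)c1)C(=O)O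
F6 | step 8 | 8,9-epoxide of 13, oxirane on the ring face opposite the aryl groups | CC(C)(C)OC(=O)[C@@H]1[C@H](c3ccc(OCc4ccccc4)c(OC)c3)[C@H]5O[C@H]5[C@H](c3ccc(OCc4ccccc4)c(OC)c3)[C@]12O[C@H](C(C)(C)C)OC2=O
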